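The plan cuts the bond between the spiro carbon (C5) and the methyl-bearing carbon (C10) of the cyclohexene ring. C5 stands two bonds from C8, the cyclopentane carbon that carries the lactone oxygen; with C8 as a ketone, C5 becomes the β-carbon of a cyclopent-2-enone, and the C10 methyl can be born from a vinyl group. One hydrogen-atom-transfer radical conjugate addition then closes the cyclohexene 6-exo, creates the quaternary spiro centre and the adjacent methyl stereocentre, both relayed from a tartrate-derived trans-acetonide at C1/C2. The precursor is a 3-dienyl cyclopent-2-enone that carries this vinyl dioxolane. Catalyst-controlled lactone annulation, methylenation and angeloylation complete the target.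

Key step: step 7

Remark on numbering (used for all intermediates): spiro carbon C5; cyclohexene ring C5–C4(=C3)–C2–C1–C10; C14 = methyl on C10; C15 = CH2O on C4; cyclopentane ring C5–C6–C7–C8–C9; lactone C11 (on C7), C12 (C=O, bonded to the oxygen on C8), C13 (=CH2). In this numbering the target is 1S,2S,5R,7R,8R,10R. Compounds 1, 9 and 25 are commercial.

Step 1
Reactants: 1 dimethyl (4R,5R)-2,2-dimethyl-1,3-dioxolane-4,5-dicarboxylate (dimethyl 2,3-O-isopropylidene-L-tartrate)
Product: 2 methyl (4R,5S)-5-(hydroxymethyl)-2,2-dimethyl-1,3-dioxolane-4-carboxylate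
Conditions: NaBH4 (0.6 equiv), MeOH, 0 °C
Reagents that add atoms: none
Why: Borohydride reduction of an α-alkoxy-activated ester; the two esters of 1 are homotopic (C2 axis), so sub-stoichiometric hydride should give one mono-alcohol (the trans hydroxy ester cannot lactonise), and no stereocentre is touched.

Step 2
Reactants: 2 methyl (4R,5S)-5-(hydroxymethyl)-2,2-dimethyl-1,3-dioxolane-4-carboxylate
Product: 4 methyl (4R,5S)-5-ethenyl-2,2-dimethyl-1,3-dioxolane-4-carboxylate, via aldehyde ester 3 (not isolated)
Conditions: (COCl)2, DMSO, CH2Cl2, −78 °C; Et3N; then Ph3P=CH2 (from Ph3PCH3Br, KHMDS), THF, −78 → 0 °C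
Reagents that add atoms: methyltriphenylphosphonium bromide (source of the ylide CH2) C[P+](c1ccccc1)(c1ccccc1)c1ccccc1.[Br-]
Why: One-pot Swern oxidation and Wittig methylenation avoids isolating the labile α-alkoxy aldehyde; the trans-dioxolane is the stable arrangement, so the α-centre should hold.

Step 3
Reactants: 4 methyl (4R,5S)-5-ethenyl-2,2-dimethyl-1,3-dioxolane-4-carboxylate
Product: 6 ethyl (Z)-3-[(4S,5S)-5-ethenyl-2,2-dimethyl-1,3-dioxolan-4-yl]-2-iodoprop-2-enoate, via aldehyde 5 (not isolated)
Conditions: DIBAL-H (1.1 equiv), CH2Cl2, −78 °C; MeOH (2 equiv); then Ph3P=C(I)CO2Et (made separately from Ph3P=CHCO2Et, NIS, K2CO3, CH2Cl2, −20 °C), −78 °C → rt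
Reagents that add atoms: ethyl 2-(triphenyl-λ5-phosphanylidene)acetate CCOC(=O)C=P(c1ccccc1)(c1ccccc1)c1ccccc1; N-iodosuccinimide O=C1CCC(=O)N1I
Why: Ester-to-aldehyde reduction through the aluminium hemiacetal and in situ Wittig olefination with the stabilised α-iodo ylide, which should place the ester trans to the dioxolane and so give the (Z)-2-iodoenoate (iodine cis to the dioxolane).

Step 4
Reactants: 6 ethyl (Z)-3-[(4S,5S)-5-ethenyl-2,2-dimethyl-1,3-dioxolan-4-yl]-2-iodoprop-2-enoate
Product: 7 (Z)-3-[(4S,5S)-5-ethenyl-2,2-dimethyl-1,3-dioxolan-4-yl]-2-iodoprop-2-en-1-ol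
Conditions: DIBAL-H (2.5 equiv), CH2Cl2, −78 °C; Rochelle salt work-up
Reagents that add atoms: none
Why: 1,2-Reduction of the enoate to the allylic alcohol (C15); alkenyl iodide, acetal and alkene geometry are not affected.

Step 5
Reactants: 7 (Z)-3-[(4S,5S)-5-ethenyl-2,2-dimethyl-1,3-dioxolan-4-yl]-2-iodoprop-2-en-1-ol
Product: 8 tert-butyldimethylsilyl ether of 7
Conditions: TBSCl, imidazole, CH2Cl2, 0 °C → rt
Reagents that add atoms: tert-butyldimethylsilyl chloride CC(C)(C)[Si](C)(C)Cl
Why: Silyl ether formation on the primary allylic alcohol, needed for the organolithium and enolate steps.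

Step 6
Reactants: 8 silyl-protected (Z)-alkenyl iodide; 9 3-ethoxycyclopent-2-en-1-one
Product: 12 3-[(E)-3-(tert-butyldimethylsilyloxy)-1-[(4S,5S)-5-ethenyl-2,2-dimethyl-1,3-dioxolan-4-yl]prop-1-en-2-yl]cyclopent-2-en-1-one (dioxolane and cyclopentenone cis on C3=C4), via alkenyllithium 10 (not isolated), via lithium alkoxide adduct 11 (not isolated)
Conditions: t-BuLi (2.1 equiv), Et2O, −78 °C; 9, −78 → −20 °C; then 1 M aq. HCl, THF, 0 °C, 15 min
Reagents that add atoms: none
Why: Iodine–lithium exchange with retention of alkene geometry, 1,2-addition to the vinylogous ester and acid-promoted hydrolysis–dehydration (Stork–Danheiser transposition) give the 3-alkenyl cyclopentenone; brief cold dilute acid should spare acetonide and silyl ether.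

Step 7
Reactants: 12 dienone with terminal vinyl group
Product: 15 spiro ketone (1S;2S;5R;10R; C8 ketone; C15 TBS ether; C1/C2 trans-acetonide), via C10 radical 13 (not isolated), via spiro keto radical 14 (not isolated)
Conditions: Fe(acac)3 (0.5 equiv), PhSiH3 (2.5 equiv), EtOH/(CH2OH)2 5:1, 0.01 M, 60 °C
Reagents that add atoms: none
Why: An iron hydride formed from Fe(acac)3 and PhSiH3 transfers a hydrogen atom to the terminal carbon C14 of the isolated vinyl group (Markovnikov), the secondary C10 radical adds to C5, the β-carbon of the cyclopentenone, and the resulting C9 α-keto radical is reduced and protonated by the solvent. The closest known reaction type is the hydrogen-atom-transfer-initiated reductive olefin coupling (Giese-type radical conjugate addition) in its intramolecular form. The cyclohexene closes in the 6-exo-trig mode, with C3=C4 inside the new ring and C9 outside it. C10 is controlled by the trans-fused dioxolane, which holds both C–O bonds equatorial in the chair-like transition state and puts the methyl group pseudo-equatorial (eclipsing H1, anti to the C1–C2 bond); C5 is controlled by the attack trajectory, which leans away from C9 and so keeps C9 anti to C3 (pseudo-equatorial) and C6 axial. The step needs hydrogen-atom transfer to the electron-neutral vinyl group and not to the electron-poor dienone, which the polarity preference of the metal hydride should secure. It also needs attack at C5 only, which the Z-alkene secures because no other acceptor carbon can be reached in a ring of six or fewer.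

Step 8
Reactants: 15 spiro ketone
Product: 17 keto ester with CH2CO2Et at C7 (both C7 epimers), via lithium enolate 16 (not isolated)
Conditions: LDA, THF, −78 °C; BrCH2CO2Et, DMPU, −78 → −30 °C
Reagents that add atoms: ethyl bromoacetate CCOC(=O)CBr
Why: Kinetic deprotonation at C7, the α-methylene remote from the quaternary spiro carbon (C9 is neopentyl), and SN2 alkylation of the enolate; the C7 configuration is left open because step 9 equilibrates it.

Step 9
Reactants: 17 keto ester
Product: 19 cis-fused γ-lactone (7R;8R; O on C8; C11 on C7), via hydroxy ester 18 (not isolated)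
Conditions: RuCl2[(S)-binap][(R,R)-dpen] (1 mol %), KOtBu (10 mol %), H2 (10 atm), i-PrOH, 25 °C; then PPTS (cat.), PhH, 50 °C
Reagents that add atoms: none
Why: Noyori-type bifunctional ketone hydrogenation under dynamic kinetic resolution: base epimerises C7, the catalyst (chosen by analogy with 2-alkylcycloalkanones, which give the cis-(1R,2R) alcohol) selects the C8 face and the cis hydroxy ester, which lactonises; the two faces of the spiro cyclopentanone are nearly alike (C14 methyl above, C15 methylene below), so catalyst control is used in place of substrate control.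

Step 10
Reactants: 19 cis-fused γ-lactone
Product: 23 α-methylene lactone (TBS ether; acetonide), via lactone enolate 20 (not isolated), via Mannich base 21 (not isolated), via methiodide 22 (not isolated)
Conditions: LDA, THF, −78 °C; CH2=NMe2+ I−, −78 → 0 °C; MeI, MeOH, rt; NaHCO3, CH2Cl2/H2O
Reagents that add atoms: N,N-dimethylmethyleneiminium iodide (Eschenmoser's salt) C=[N+](C)C.[I-]
Why: Mannich alkylation of the lactone enolate, quaternisation and base-induced elimination install the exocyclic methylene (α-methylenation); no stereocentre is formed or lost.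

Step 11
Reactants: 23 α-methylene lactone silyl ether
Product: 24 primary allylic alcohol (C15–OH)
Conditions: HF·pyridine, pyridine/THF, 0 °C → rt
Reagents that add atoms: none
Why: Fluoride cleavage of the primary silyl ether under buffered conditions that the acetonide and the base-sensitive α-methylene lactone tolerate.

Step 12
Reactants: 24 primary allylic alcohol; 25 angelic acid ((Z)-2-methylbut-2-enoic acid)
Product: 26 angelate ester of 24 (acetonide still in place)
Conditions: 25, 2,4,6-Cl3C6H2COCl, Et3N, PhMe, rt; then 24, PhMe, 80 °C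
Reagents that add atoms: none
Why: Yamaguchi-type esterification through the mixed anhydride without DMAP, conditions under which the (Z)-angelate should not isomerise to the tiglate; the only free hydroxyl is the primary allylic one.

Step 13
Reactants: 26 angelate acetonide
Product: 27 target CNP0224912.1
Conditions: AcOH/H2O 4:1, 40 °C
Reagents that add atoms: none
Why: Acid-catalysed hydrolysis of the strained trans-fused acetonide releases the trans-diol; the ester, the allylic system and the α-methylene lactone should survive mild aqueous acetic acid.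

Compound list
1 | dimethyl (4R,5R)-2,2-dimethyl-1,3-dioxolane-4,5-dicarboxylate | COC(=O)[C@@H]1OC(C)(C)O[C@H]1C(=O)OC | starting material
2 | methyl (4R,5S)-5-(hydroxymethyl)-2,2-dimethyl-1,3-dioxolane-4-carboxylate | OC[C@@H]1OC(C)(C)O[C@H]1C(=O)OC | intermediate
3 | methyl (4R,5R)-5-formyl-2,2-dimethyl-1,3-dioxolane-4-carboxylate (not isolated) | O=C[C@@H]1OC(C)(C)O[C@H]1C(=O)OC | intermediate
4 | methyl (4R,5S)-5-ethenyl-2,2-dimethyl-1,3-dioxolane-4-carboxylate | C=C[C@@H]1OC(C)(C)O[C@H]1C(=O)OC | intermediate
5 | (4R,5S)-5-ethenyl-2,2-dimethyl-1,3-dioxolane-4-carbaldehyde (not isolated) | C=C[C@@H]1OC(C)(C)O[C@H]1C=O | intermediate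
6 | ethyl (Z)-3-[(4S,5S)-5-ethenyl-2,2-dimethyl-1,3-dioxolan-4-yl]-2-iodoprop-2-enoate | C=C[C@@H]1OC(C)(C)O[C@H]1/C=C(\I)C(=O)OCC | intermediate
7 | (Z)-3-[(4S,5S)-5-ethenyl-2,2-dimethyl-1,3-dioxolan-4-yl]-2-iodoprop-2-en-1-ol | C=C[C@@H]1OC(C)(C)O[C@H]1/C=C(\I)CO | intermediate
8 | tert-butyldimethylsilyl ether of 7 | C=C[C@@H]1OC(C)(C)O[C@H]1/C=C(\I)CO[Si](C)(C)C(C)(C)C | intermediate
9 | 3-ethoxycyclopent-2-en-1-one | CCOC1=CC(=O)CC1 | starting material
10 | alkenyllithium from 8 (not isolated) | C=C[C@@H]1OC(C)(C)O[C@H]1/C=C(\[Li])CO[Si](C)(C)C(C)(C)C | intermediate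
11 | lithium 1-alkenyl-3-ethoxycyclopent-2-en-1-olate, carbinol epimers (not isolated) | C=C[C@@H]1OC(C)(C)O[C@H]1/C=C(\C2(O[Li])C=C(OCC)CC2)CO[Si](C)(C)C(C)(C)C | intermediate
12 | 3-[(E)-3-(tert-butyldimethylsilyloxy)-1-[(4S,5S)-5-ethenyl-2,2-dimethyl-1,3-dioxolan-4-yl]prop-1-en-2-yl]cyclopent-2-en-1-one | C=C[C@@H]1OC(C)(C)O[C@H]1/C=C(\C2=CC(=O)CC2)CO[Si](C)(C)C(C)(C)C | intermediate
13 | secondary C10 radical from 12 (not isolated) | C[CH][C@@H]1OC(C)(C)O[C@H]1/C=C(\C2=CC(=O)CC2)CO[Si](C)(C)C(C)(C)C | intermediate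
14 | spiro C9 α-keto radical (not isolated) | O=C1[CH][C@@]2(CC1)C(CO[Si](C)(C)C(C)(C)C)=C[C@@H]3OC(C)(C)O[C@H]3[C@@H]2C | intermediate
15 | spiro ketone: cyclopentanone (C8=O) spiro at C5 to the cyclohexene C5–C4(CH2OTBS)=C3–C2–C1–C10(CH3), C1/C2 trans-acetonide; 1S,2S,5R,10R | O=C1C[C@@]2(CC1)C(CO[Si](C)(C)C(C)(C)C)=C[C@@H]3OC(C)(C)O[C@H]3[C@@H]2C | intermediate
16 | lithium C7–C8 enolate of 15 (not isolated) | [Li]OC1=CC[C@]2(C1)C(CO[Si](C)(C)C(C)(C)C)=C[C@@H]3OC(C)(C)O[C@H]3[C@@H]2C | intermediate
17 | keto ester: 15 with CH2CO2Et on C7, C7 epimers | O=C1C[C@@]2(CC1CC(=O)OCC)C(CO[Si](C)(C)C(C)(C)C)=C[C@@H]3OC(C)(C)O[C@H]3[C@@H]2C | intermediate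
18 | cis hydroxy ester, 7R,8R (not isolated) | O[C@@H]1C[C@@]2(C[C@@H]1CC(=O)OCC)C(CO[Si](C)(C)C(C)(C)C)=C[C@@H]3OC(C)(C)O[C@H]3[C@@H]2C | intermediate
19 | cis-fused γ-lactone (C12 to O on C8; C11 on C7), TBS ether, acetonide; 1S,2S,5R,7R,8R,10R | O=C1O[C@@H]2C[C@@]3(C[C@@H]2C1)C(CO[Si](C)(C)C(C)(C)C)=C[C@@H]4OC(C)(C)O[C@H]4[C@@H]3C | intermediate
20 | lithium enolate of lactone 19 (not isolated) | [Li]OC=1O[C@@H]2C[C@@]3(C[C@@H]2C=1)C(CO[Si](C)(C)C(C)(C)C)=C[C@@H]4OC(C)(C)O[C@H]4[C@@H]3C | intermediate
21 | α-(dimethylaminomethyl) lactone, C11 epimers (not isolated) | CN(C)CC1C(=O)O[C@@H]2C[C@@]3(C[C@H]12)C(CO[Si](C)(C)C(C)(C)C)=C[C@@H]4OC(C)(C)O[C@H]4[C@@H]3C | intermediate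
22 | trimethylammonium iodide of 21 (not isolated) | C[N+](C)(C)CC1C(=O)O[C@@H]2C[C@@]3(C[C@H]12)C(CO[Si](C)(C)C(C)(C)C)=C[C@@H]4OC(C)(C)O[C@H]4[C@@H]3C.[I-] | intermediate
23 | α-methylene lactone, TBS ether, acetonide | C=C1C(=O)O[C@@H]2C[C@@]3(C[C@H]12)C(CO[Si](C)(C)C(C)(C)C)=C[C@@H]4OC(C)(C)O[C@H]4[C@@H]3C | intermediate
24 | α-methylene lactone, C15 primary allylic alcohol, acetonide | C=C1C(=O)O[C@@H]2C[C@@]3(C[C@H]12)C(CO)=C[C@@H]4OC(C)(C)O[C@H]4[C@@H]3C | intermediate
25 | angelic acid, (Z)-2-methylbut-2-enoic acid | C/C=C(/C)C(=O)O | starting material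
26 | C15 angelate, acetonide | C=C1C(=O)O[C@@H]2C[C@@]3(C[C@H]12)C(COC(=O)/C(C)=C\C)=C[C@@H]4OC(C)(C)O[C@H]4[C@@H]3C | intermediate
27 | CNP0224912.1 | C=C1C(=O)O[C@@H]2C[C@@]3(C[C@H]12)C(COC(=O)/C(C)=C\C)=C[C@H](O)[C@@H](O)[C@@H]3C | target

Total step count: 13. Longest linear sequence: 13 steps (1 → 27).

Steps most likely to fail

Step 7. The hydrogen atom may go to the cross-conjugated dienone and not to the monosubstituted vinyl group, giving reduction without ring closure. The trisubstituted C3=C4 alkene of the product may be reduced further, and the two orientations of the enone may be poorly discriminated at C5. Fallback, from 8 back to 15: Markovnikov hydration of the vinyl group of 8 by oxymercuration–demercuration (Hg(OAc)2, THF/H2O; NaBH4, NaOH) should give the secondary C10 alcohol F1 (both epimers usable). The sequence of step 6 with one extra equivalent of base should give the hydroxy dienone F2, and Appel bromination (CBr4, PPh3, CH2Cl2) the secondary bromide F3. Slow addition of Bu3SnH/AIBN in benzene at 80 °C then generates the same C10 radical by bromine abstraction, with no metal hydride near the dienone, and the 6-exo cyclisation returns to the route at 15.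

Step 9. Hydride may be delivered to the wrong face of C8, or C7 may epimerise too slowly, so that the lactone grows on the face of C10 and not on the face of C4. Fallback, from 17 back to 19: dehydrogenation (IBX, DMSO/PhMe, 70 °C) should give the 2-substituted cyclopentenone F4 and so remove the C7 stereocentre. Corey–Bakshi–Shibata reduction ((S)-Me-CBS, BH3·SMe2, −20 °C) sets C8 (R) under catalyst control, and the allylic alcohol lactonises (PPTS) to the β,γ-unsaturated lactone F5. DBU moves the double bond into conjugation to give the butenolide F6. Copper hydride conjugate reduction ([(Ph3P)CuH]6, PhH) then adds hydride to C7 on the face of H8, because only the cis-fused bicycle is accessible, and returns to the route at 19.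

Step 6. The 2-lithioallyl silyl ether may lose silyloxide (allene formation) or suffer silyl migration, and the alkenyllithium may enolise the vinylogous ester and not add to it. Fallback, from 8 and 9 back to 12: 9 is converted with Bu3SnLi (THF, −78 °C; aqueous acid) into 3-(tributylstannyl)cyclopent-2-en-1-one F7. Stille coupling of F7 with 8 (Pd2(dba)3, AsPh3, CuI, NMP, 50 °C) forms the C4–C5 bond with retention of alkene geometry and returns to the route at 12.

Further compounds
F1 | step 7 | secondary C10 alcohol from hydration of 8, C10 epimers | CC(O)[C@@H]1OC(C)(C)O[C@H]1/C=C(\I)CO[Si](C)(C)C(C)(C)C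
F2 | step 7 | hydroxy dienone, C10 epimers | CC(O)[C@@H]1OC(C)(C)O[C@H]1/C=C(\C2=CC(=O)CC2)CO[Si](C)(C)C(C)(C)C
F3 | step 7 | secondary C10 bromide, C10 epimers | CC(Br)[C@@H]1OC(C)(C)O[C@H]1/C=C(\C2=CC(=O)CC2)CO[Si](C)(C)C(C)(C)C
F4 | step 9 | cyclopentenone ester (C6=C7, CH2CO2Et on C7) | O=C1C[C@@]2(C=C1CC(=O)OCC)C(CO[Si](C)(C)C(C)(C)C)=C[C@@H]3OC(C)(C)O[C@H]3[C@@H]2C
F5 | step 9 | β,γ-unsaturated lactone (C6=C7), 8R | O=C1O[C@@H]2C[C@@]3(C=C2C1)C(CO[Si](C)(C)C(C)(C)C)=C[C@@H]4OC(C)(C)O[C@H]4[C@@H]3C
F6 | step 9 | butenolide (C7=C11), 8R | O=C1O[C@@H]2C[C@@]3(CC2=C1)C(CO[Si](C)(C)C(C)(C)C)=C[C@@H]4OC(C)(C)O[C@H]4[C@@H]3C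
F7 | step 6 | 3-(tributylstannyl)cyclopent-2-en-1-one | CCCC[Sn](CCCC)(CCCC)C1=CC(=O)CC1
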